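In a closed stirred flask, the set-up called dawn, the catalyst goes round a cycle, and each round uses one substrate and one coupling partner and gives one target and one by-product. The four set-ups share their charges and differ in vessel and feed.

| flask | substrate | coupling partner | free catalyst | time | remark |
|---|---|---|---|---|---|
| winter | 0.10 M | 1.00 equiv (fed, over 3.00 min) | 2 mol% | 3.0 min | all but coupling partner at the start; coupling partner goes in evenly over 3.00 min, the run ends at 3.0 min |
| dusk | 0.10 M | 1.00 equiv | 2 mol% |  | a single well-mixed tank run continuously and read at steady state, 3.0 min in it on average |
| midnight | 0.10 M (fed, over 3.00 min) | 1.00 equiv | 2 mol% | 3.0 min | a stirred flask in which substrate is dosed at a steady rate over 3.00 min without added volume, worked up at 3.0 min |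
| dawn | 0.10 M | 1.00 equiv | 2 mol% | 3.0 min | everything together in a closed stirred flask, run for 3.0 min |

- the set-up with the highest amount of target at the outlet or at the end, in percent of the substrate put in ("none" if the first two lie within 2 percentage points) (winter / dusk / midnight / dawn / none)
- amount of target at the outlet or at the end, in percent of the substrate put in, winter
- amount of target at the outlet or at the end, in percent of the substrate put in, dusk
- amount of target at the outlet or at the end, in percent of the substrate put in, midnight
- amount of target at the outlet or at the end, in percent of the substrate put in, dawn

- in percentages every species weighs as the substrate in it: one side product counts as two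
- two of one species on the left: rate k times its square, two consumed each time
- the stated concentrations are those of everything mixed, before any reaction; amounts are the same in each set-up
- the feed brings no volume worth counting
- run time (winter): 3.0 min

    substrate + target → side product (k1 = 0.14 M⁻¹ min⁻¹)
    catalyst intermediate B → by-product + catalyst intermediate C (k2 = 1100 min⁻¹)
    catalyst intermediate D → free catalyst + target (k3 = 17 min⁻¹)
    2 catalyst intermediate B → spent catalyst (k4 = 19 M⁻¹ min⁻¹)
    target + free catalyst ⇌ isomer of the product + free catalyst, rate k5*[free catalyst]*[target] forward; the back reaction follows from the equilibrium constant (K5 = 0.93, k5 = 140 M⁻¹ min⁻¹)
    catalyst intermediate A → catalyst intermediate B (k6 = 34 min⁻¹)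
    coupling partner + free catalyst ⇌ catalyst intermediate A (K7 = 8.0 M⁻¹, k7 = 4500 M⁻¹ min⁻¹)
    substrate + catalyst intermediate C → catalyst intermediate D (k8 = 250 M⁻¹ min⁻¹)

I reckoned dawn, and I worked with the fraction left, not the fraction made. Part of a round is fixed: catalyst intermediate A becoming B, B becoming C, and D releasing free catalyst and target take 0.0891 min together. The other part is waiting: C waits for substrate, and free catalyst waits for coupling partner, counting the times A falls apart again. At the charged concentrations this comes to 0.0790 min. Their sum at the charge, 0.168 min, is what I carried: the round time, the minutes one catalyst needs for one whole round, the inverse of the turnover frequency. At any moment in dawn, with the two reagents level,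

round time = fixed part + waiting part × [substrate charged]/[substrate]

First I took the main cycle with the round time held at the charge. Then 3.0 min gives 17.9 rounds, and each round uses 2 mol% of the substrate, so 35.7% would be gone.

Next I let the reagents run down. They start equal and go one for one, so they share one fraction left, x, and summing the round time over each small fall in x gives

fixed part × (share gone) + waiting part × ln(charge/left) = loading × time = 0.0600 min

A first try, treating the whole round as waiting, gives x = 70.0%. One correction gives x = 67.5%, so 32.5% has reacted. By then the round time has stretched to 0.206 min, longer than at the start.

Last came the losses from target. Free catalyst also turns target into its isomer, and free catalyst holds 28.0% of the round at the end. Taking target as on average half the run old, the forward step takes 11.8% of it. Substrate meeting target takes 2.10% more, with substrate held as charged. That left 28.0% target in dawn. I ranked the other set-ups below dawn, without a number.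

The forecast named dawn as best, with 20% for winter, 24.6% for dusk, 21.5% for midnight and 28.3% for dawn, on the grounds that “anything that keeps a reagent low (dosing, or the tank running at outlet concentrations) loses rate”.

The simulation gave dawn as best, with 20.0% for winter, 23.8% for dusk, 21.3% for midnight and 28.2% for dawn.

In dawn, substrate stood at 67.2% of its charge at 3.00 min, beside my 67.5%. At that reading the round time is 0.207 min, against 0.168 min at the charge. The same quantity serves the dusk tank, where coupling partner reads 0.0696 M and the catalyst works at that level throughout. Taking substrate level with it, the round time there is 0.203 min. Over 3.0 min on average I reckoned that as 14.8 rounds, or 29.6% of the charge consumed in the dusk tank.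

The constants used here are assumed.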